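(The earlier runs and the new flask come from a simulation for an exercise, noise included.)

Target appears late in both runs and then faster and faster, a lag (induction period), so the way it grows with time brackets what more catalyst can do.

| setting | theta | zeta | flask |
|---|---|---|---|
| starting material | 27 mM | 18 mM | 27 mM |
| precatalyst | 0.02 mol% | 0.02 mol% | 0.02 mol% |
| remark | the very flask that is asked about, followed so far | run made earlier |  |

| run | time / min | target / % | starting material / % |
|---|---|---|---|
| theta | 2.00 | 0 | 99.7 |
| theta | 6.00 | 0 | 99.6 |
| theta | 10.0 | 0.5 | 99.0 |
| theta | 15.0 | 1.3 | 98.6 |
| zeta | 15.0 | 1.3 | 98.7 |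
| zeta | 30.0 | 5.7 | 94.3 |
| zeta | 50.0 | 14.1 | 85.9 |
| zeta | 60.0 | 19.0 | 80.6 |

(scatter of a reading: 0.3 percentage points)

* factor on the rate of making target when 10% of the starting material are converted if precatalyst is charged twice over
* factor on the rate when 10% of the starting material are converted if precatalyst is charged at 0.1 mol% instead



At equal loading, the theta and zeta runs read 1.3% and 1.3% target at 15.0 min, so the reckoning here takes the longer zeta curve for this flask. Suppose the fraction of target grows as the charge of precatalyst times time to a power n, with the rate proportional to the awake catalyst. A larger charge then reaches 10% conversion sooner, and the rate there goes as the charge to the power 1/n. A catalyst awake from the start has n = 1, and doubling gives 2: the upper bound. A catalyst waking in step with time makes target as time squared, and doubling gives 1.41: the lower bound.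

Between 30.0 min and 60.0 min, target in the zeta run climbs across 10% from 5.7% to 19.0%. This reading gives 0.576 for the loading exponent, the power of the precatalyst charge in the rate at fixed conversion. Doubling is then worth 1.49, and 0.1 mol% is worth 2.53.

The forecast, reasoning that “more precatalyst reaches 10 % earlier, when less of it has activated”, gives 1.47 (1.2 to 1.8) and 2.5 (1.8 to 3.5). Its doubling factor lies inside the bracket, above 1.41 and below 2.

The flask gives a factor of 1.47 for a charge raised by a factor of 2, an exponent of 0.556 against the 0.576 read from the zeta run. The second flask, at 0.1 mol%, gives 2.40, where the carried exponent gives 2.53.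

starting material + enzyme ⇌ complex (K = 460 M⁻¹, k = 62000 M⁻¹ min⁻¹); complex → enzyme + target (k = 82.0 min⁻¹); precatalyst → enzyme (k = 0.00960 min⁻¹) The precatalyst wakes with a time constant of 1.74 h, longer than the 0.674 h this flask takes to reach 10% conversion. Precatalyst still holds 64.9% of the catalyst in this flask at 0.750 h, and 42.1% at 1.50 h.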